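Ring C is disconnected at the O1–C2 bond. C2 is benzylic to ring B and para to the C4' hydroxyl, so it can serve as the methide carbon of a para-quinone methide, while C3 corresponds to the carbinol of an (R)-aryllactic acid from D-tyrosine. In one operation the key step oxidises the ring-B CH2 of an open-chain (R)-2-hydroxy-1,3-diarylpropan-1-one and lets the ring-A phenol oxygen add to the methide carbon, closing ring C and setting C2 trans to the C3 hydroxyl. The precursor has all phenols free and bromine at the future C6, C8 and C3' positions as oxidation-proof stand-ins for the prenyl groups, which are installed afterwards by Stille coupling.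

Key step: step 10

Remark: cyclised compounds and all discussion use flavanone numbering (O1, C2, C3, C4; ring A C5 to C8; ring B primed); the cyclisation precursor is designed with a free C7 hydroxyl, and ring B is kept as its TIPS ether while ring A is brominated so that only ring A is halogenated.

Step 1
Reactants: 1 D-tyrosine
Product: 2 3-bromo-D-tyrosine, (R)-2-amino-3-(3-bromo-4-hydroxyphenyl)propanoic acid
Conditions: Br2 (1.0 equiv), HBr/AcOH, rt; isoelectric precipitation from water (pH 5–6)
Reagents that add atoms: bromine, BrBr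
Why: Electrophilic aromatic bromination: in strong acid the ammonium side chain is inert, the phenol directs bromine to its ortho position (C3 of the tyrosine ring), and the first bromine deactivates the ring toward a second substitution, while the stereocentre is not involved.

Step 2
Reactants: 2 3-bromo-D-tyrosine
Product: 5 (R)-3-(3-bromo-4-hydroxyphenyl)-2-hydroxypropanoic acid, via diazonium carboxylate 3 (not isolated), via alpha-lactone 4 (not isolated)
Conditions: NaNO2 (1.5 equiv), 1 M aq H2SO4, 0 °C → rt
Reagents that add atoms: water, O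
Why: Diazotisation of the α-amino acid gives diazonium carboxylate 3, whose carboxylate displaces N2 with inversion to α-lactone 4 and water reopens it with a second inversion (neighbouring-group participation), so the hydroxyl replaces the amine with net retention and the (R) centre is kept.

Step 3
Reactants: 5 (R)-3-(3-bromo-4-hydroxyphenyl)-2-hydroxypropanoic acid
Product: 7 (R)-3-(3-bromo-4-hydroxyphenyl)-2-hydroxy-N-methoxy-N-methylpropanamide, via benzotriazolyl ester 6 (not isolated)
Conditions: MeNH(OMe)·HCl (1.3 equiv), EDC·HCl (1.3 equiv), HOBt (1.2 equiv), N-methylmorpholine (1.4 equiv), DMF/CH2Cl2, 0 °C → rt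
Reagents that add atoms: N,O-dimethylhydroxylamine hydrochloride, CNOC.Cl
Why: Carbodiimide amide coupling via the benzotriazolyl active ester 6: the free amine is far more nucleophilic than the phenol or the secondary hydroxyl, and an α-hydroxy acid has no azlactone pathway for racemisation.

Step 4
Reactants: 7 (R)-3-(3-bromo-4-hydroxyphenyl)-2-hydroxy-N-methoxy-N-methylpropanamide
Product: 9 (R)-3-[3-bromo-4-(triisopropylsilyloxy)phenyl]-2-(tert-butyldimethylsilyloxy)-N-methoxy-N-methylpropanamide, via phenol TIPS ether 8 (not isolated)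
Conditions: TIPSCl (1.05 equiv), imidazole (4 equiv), DMF, 0 °C → rt; then TBSCl (1.6 equiv), 40 °C
Reagents that add atoms: chlorotriisopropylsilane (TIPSCl), CC(C)[Si](Cl)(C(C)C)C(C)C; tert-butylchlorodimethylsilane (TBSCl), CC(C)(C)[Si](C)(C)Cl
Why: Silyl ether formation in two stages in one flask: the bulky silyl chloride reacts only with the acidic phenol (8), and the smaller TBSCl then caps the secondary alcohol, giving two silyl ethers of deliberately different acid lability.

Step 5
Reactants: 10 4-bromoresorcinol
Product: 11 1-bromo-2,4-bis(methoxymethoxy)benzene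
Conditions: MOMCl (2.4 equiv), i-Pr2NEt (3 equiv), CH2Cl2, 0 °C → rt
Reagents that add atoms: chloromethyl methyl ether (MOMCl), COCCl
Why: O-Alkylation of both phenols with the reactive chloromethyl ether under amine base (Williamson-type acetal formation), giving ethers that tolerate the later lithiation and stabilise the aryllithium by coordination.

Step 6
Reactants: 11 1-bromo-2,4-bis(methoxymethoxy)benzene; 9 (R)-3-[3-bromo-4-(triisopropylsilyloxy)phenyl]-2-(tert-butyldimethylsilyloxy)-N-methoxy-N-methylpropanamide
Product: 14 (R)-1-[2,4-bis(methoxymethoxy)phenyl]-3-[3-bromo-4-(triisopropylsilyloxy)phenyl]-2-(tert-butyldimethylsilyloxy)propan-1-one, via aryllithium 12 (not isolated), via tetrahedral lithium adduct 13 (not isolated)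
Conditions: 11 (1.25 equiv), n-BuLi (1.2 equiv), THF, −78 °C; then 9 (1.0 equiv), −78 → −40 °C; AcOH quench
Reagents that add atoms: none
Why: Bromine–lithium exchange followed by Weinreb ketone synthesis: aryllithium 12 adds once to the amide to give the chelated tetrahedral adduct 13, which collapses to the ketone only on quench, the α-silyloxy centre is not deprotonated at −78 °C so (R) is retained, and the slight deficit of n-BuLi relative to 11 leaves no alkyllithium to exchange with the ring-B bromide.

Step 7
Reactants: 14 (R)-1-[2,4-bis(methoxymethoxy)phenyl]-3-[3-bromo-4-(triisopropylsilyloxy)phenyl]-2-(tert-butyldimethylsilyloxy)propan-1-one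
Product: 15 (R)-3-[3-bromo-4-(triisopropylsilyloxy)phenyl]-1-(2,4-dihydroxyphenyl)-2-hydroxypropan-1-one
Conditions: HCl (1.25 M in MeOH), rt
Reagents that add atoms: none
Why: Acid-catalysed acetal methanolysis and silyl ether solvolysis: aryl methoxymethyl ethers and the secondary alkyl TBS ether cleave in dilute methanolic HCl at rt, whereas the hindered aryl TIPS ether is far more resistant, and these mild conditions should not enolise the hydrogen-bonded aryl ketone, so the carbinol configuration is kept.

Step 8
Reactants: 15 (R)-3-[3-bromo-4-(triisopropylsilyloxy)phenyl]-1-(2,4-dihydroxyphenyl)-2-hydroxypropan-1-one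
Product: 16 (R)-3-[3-bromo-4-(triisopropylsilyloxy)phenyl]-1-(3,5-dibromo-2,4-dihydroxyphenyl)-2-hydroxypropan-1-one
Conditions: NBS (2.05 equiv), MeCN, −10 → 0 °C
Reagents that add atoms: N-bromosuccinimide, O=C1CCC(=O)N1Br
Why: Electrophilic aromatic bromination of the free resorcinol-type ring at its two positions ortho/para to the hydroxyls (C3 and C5 of the acyl ring), while ring B, a brominated aryl silyl ether, is too deactivated to react with NBS at this temperature.

Step 9
Reactants: 16 (R)-3-[3-bromo-4-(triisopropylsilyloxy)phenyl]-1-(3,5-dibromo-2,4-dihydroxyphenyl)-2-hydroxypropan-1-one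
Product: 17 (R)-3-(3-bromo-4-hydroxyphenyl)-1-(3,5-dibromo-2,4-dihydroxyphenyl)-2-hydroxypropan-1-one
Conditions: TBAF (1.2 equiv), AcOH (1.5 equiv), THF, 0 °C
Reagents that add atoms: none
Why: Fluoride-mediated desilylation (Si–F bond formation drives cleavage of the aryl silyl ether), buffered with acetic acid so that the α-hydroxy ketone never meets free base.

Step 10
Reactants: 17 (R)-3-(3-bromo-4-hydroxyphenyl)-1-(3,5-dibromo-2,4-dihydroxyphenyl)-2-hydroxypropan-1-one
Product: 19 (2R,3R)-6,8-dibromo-2-(3-bromo-4-hydroxyphenyl)-3,7-dihydroxychroman-4-one, via quinone methide 18 (not isolated)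
Conditions: DDQ (1.05 equiv), 1,4-dioxane, 15 °C → rt (warm to 50 °C only if needed)
Reagents that add atoms: none
Why: DDQ removes hydride from the ring-B CH2 para to the free C4' hydroxyl, giving quinone methide 18, whose exocyclic carbon is attacked by the ring-A hydroxyl ortho to the ketone (future O1) with rearomatisation of ring B. The closest known reaction type is the quinone-mediated oxidation of 4-alkylphenols to para-quinone methides with intramolecular phenol capture, as used to turn 1,3-diarylpropanes into flavans and 2'-hydroxydihydrochalcones into flavanones. Ring C forms by a 6-exo-trig oxa-Michael closure. The new C2 stereocentre is controlled by the existing C3 carbinol: in the chair-like transition state the C3 hydroxyl (hydrogen-bonded to C4=O) and the ring-B residue both sit pseudo-equatorial, which should give the 2,3-trans (2R,3R) isomer, also the thermodynamic product if the closure is reversible. Chemoselectivity is secured because ring A carries no oxidisable para-alkyl group and is deactivated by two bromines and the acyl group, and because bromine, unlike an ortho-prenyl group, cannot be dehydrogenated to a chromene. Over-oxidation to the flavonol is limited by one equivalent of DDQ at or below rt and by the electron-poor brominated ring B of the product, whose C2–H is further deactivated by the adjacent C3–OH and C4=O.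

Step 11
Reactants: 19 (2R,3R)-6,8-dibromo-2-(3-bromo-4-hydroxyphenyl)-3,7-dihydroxychroman-4-one
Product: 20 (2R,3R)-6,8-dibromo-2-[3-bromo-4-(methoxymethoxy)phenyl]-3-hydroxy-7-(methoxymethoxy)chroman-4-one
Conditions: MOMCl (2.3 equiv), i-Pr2NEt (3.5 equiv), CH2Cl2, 0 °C
Reagents that add atoms: chloromethyl methyl ether (MOMCl), COCCl
Why: O-Alkylation of the two phenols, which are far more acidic than the hydrogen-bonded C3 hydroxyl, under mild amine base at 0 °C; capping C4'-OH blocks ring opening through a quinone methide and capping the acidic C7-OH prevents protonolysis of the allylstannane in the next step.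

Step 12
Reactants: 20 (2R,3R)-6,8-dibromo-2-[3-bromo-4-(methoxymethoxy)phenyl]-3-hydroxy-7-(methoxymethoxy)chroman-4-one; 21 tributyl(3-methylbut-2-enyl)stannane
Product: 22 (2R,3R)-3-hydroxy-7-(methoxymethoxy)-2-[4-(methoxymethoxy)-3-(3-methylbut-2-enyl)phenyl]-6,8-bis(3-methylbut-2-enyl)chroman-4-one
Conditions: Pd(PPh3)4 (15 mol %), 21 (4.5 equiv), degassed DMF, 95 °C
Reagents that add atoms: tributyl(3-methylbut-2-enyl)stannane (21), CC(C)=CC[Sn](CCCC)(CCCC)CCCC
Why: Threefold Stille cross-coupling: oxidative addition of zerovalent palladium into each aryl bromide, transmetallation of the prenyl group from tin and reductive elimination at the less hindered primary terminus should give the linear 3-methylbut-2-enyl groups under neutral conditions that leave C2 and C3 untouched.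

Step 13
Reactants: 22 (2R,3R)-3-hydroxy-7-(methoxymethoxy)-2-[4-(methoxymethoxy)-3-(3-methylbut-2-enyl)phenyl]-6,8-bis(3-methylbut-2-enyl)chroman-4-one
Product: 23 lespeflorin B3, (2R,3R)-3,7-dihydroxy-2-[4-hydroxy-3-(3-methylbut-2-enyl)phenyl]-6,8-bis(3-methylbut-2-enyl)chroman-4-one
Conditions: HCl (1 M in MeOH), rt
Reagents that add atoms: none
Why: Acid-catalysed acetal methanolysis of the two aryl methoxymethyl ethers in dilute methanolic HCl at rt, conditions mild enough to leave the trisubstituted prenyl alkenes unprotonated and the trans-dihydroflavonol configuration intact.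

Compound list
1 | D-tyrosine, (R)-2-amino-3-(4-hydroxyphenyl)propanoic acid | N[C@H](Cc1ccc(O)cc1)C(=O)O | starting material
2 | 3-bromo-D-tyrosine, (R)-2-amino-3-(3-bromo-4-hydroxyphenyl)propanoic acid | N[C@H](Cc1ccc(O)c(Br)c1)C(=O)O | intermediate
3 | (R)-3-(3-bromo-4-hydroxyphenyl)-2-diazoniopropanoate (diazonium carboxylate, not isolated) | N#[N+][C@H](Cc1ccc(O)c(Br)c1)C(=O)[O-] | intermediate
4 | (S)-3-(3-bromo-4-hydroxybenzyl)oxiran-2-one (alpha-lactone, not isolated) | O=C1O[C@H]1Cc1ccc(O)c(Br)c1 | intermediate
5 | (R)-3-(3-bromo-4-hydroxyphenyl)-2-hydroxypropanoic acid | O[C@H](Cc1ccc(O)c(Br)c1)C(=O)O | intermediate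
6 | 1H-benzotriazol-1-yl (R)-3-(3-bromo-4-hydroxyphenyl)-2-hydroxypropanoate (active ester, not isolated) | O=C(On1nnc2ccccc12)[C@H](O)Cc1ccc(O)c(Br)c1 | intermediate
7 | (R)-3-(3-bromo-4-hydroxyphenyl)-2-hydroxy-N-methoxy-N-methylpropanamide | CON(C)C(=O)[C@H](O)Cc1ccc(O)c(Br)c1 | intermediate
8 | (R)-3-[3-bromo-4-(triisopropylsilyloxy)phenyl]-2-hydroxy-N-methoxy-N-methylpropanamide (not isolated) | CON(C)C(=O)[C@H](O)Cc1ccc(O[Si](C(C)C)(C(C)C)C(C)C)c(Br)c1 | intermediate
9 | (R)-3-[3-bromo-4-(triisopropylsilyloxy)phenyl]-2-(tert-butyldimethylsilyloxy)-N-methoxy-N-methylpropanamide | CON(C)C(=O)[C@H](O[Si](C)(C)C(C)(C)C)Cc1ccc(O[Si](C(C)C)(C(C)C)C(C)C)c(Br)c1 | intermediate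
10 | 4-bromoresorcinol (4-bromobenzene-1,3-diol) | Oc1ccc(Br)c(O)c1 | starting material
11 | 1-bromo-2,4-bis(methoxymethoxy)benzene | COCOc1ccc(Br)c(OCOC)c1 | intermediate
12 | [2,4-bis(methoxymethoxy)phenyl]lithium (not isolated) | [Li]c1ccc(OCOC)cc1OCOC | intermediate
13 | lithium alkoxide of the tetrahedral N-methoxy-N-methyl hemiaminal from 12 and 9, (2R) carbinol, hemiaminal carbon unassigned (not isolated) | CON(C)C(O[Li])(c1ccc(OCOC)cc1OCOC)[C@H](O[Si](C)(C)C(C)(C)C)Cc1ccc(O[Si](C(C)C)(C(C)C)C(C)C)c(Br)c1 | intermediate
14 | (R)-1-[2,4-bis(methoxymethoxy)phenyl]-3-[3-bromo-4-(triisopropylsilyloxy)phenyl]-2-(tert-butyldimethylsilyloxy)propan-1-one | O=C([C@H](O[Si](C)(C)C(C)(C)C)Cc1ccc(O[Si](C(C)C)(C(C)C)C(C)C)c(Br)c1)c1ccc(OCOC)cc1OCOC | intermediate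
15 | (R)-3-[3-bromo-4-(triisopropylsilyloxy)phenyl]-1-(2,4-dihydroxyphenyl)-2-hydroxypropan-1-one | O=C([C@H](O)Cc1ccc(O[Si](C(C)C)(C(C)C)C(C)C)c(Br)c1)c1ccc(O)cc1O | intermediate
16 | (R)-3-[3-bromo-4-(triisopropylsilyloxy)phenyl]-1-(3,5-dibromo-2,4-dihydroxyphenyl)-2-hydroxypropan-1-one | O=C([C@H](O)Cc1ccc(O[Si](C(C)C)(C(C)C)C(C)C)c(Br)c1)c1cc(Br)c(O)c(Br)c1O | intermediate
17 | (R)-3-(3-bromo-4-hydroxyphenyl)-1-(3,5-dibromo-2,4-dihydroxyphenyl)-2-hydroxypropan-1-one (key-step precursor) | O=C([C@H](O)Cc1ccc(O)c(Br)c1)c1cc(Br)c(O)c(Br)c1O | intermediate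
18 | (R)-3-(3-bromo-4-oxocyclohexa-2,5-dien-1-ylidene)-1-(3,5-dibromo-2,4-dihydroxyphenyl)-2-hydroxypropan-1-one (para-quinone methide, exocyclic alkene geometry immaterial, not isolated) | O=C([C@H](O)C=C1C=CC(=O)C(Br)=C1)c1cc(Br)c(O)c(Br)c1O | intermediate
19 | (2R,3R)-6,8-dibromo-2-(3-bromo-4-hydroxyphenyl)-3,7-dihydroxychroman-4-one (key-step product) | Brc1cc([C@H]2Oc3c(cc(Br)c(O)c3Br)C(=O)[C@@H]2O)ccc1O | intermediate
20 | (2R,3R)-6,8-dibromo-2-[3-bromo-4-(methoxymethoxy)phenyl]-3-hydroxy-7-(methoxymethoxy)chroman-4-one | Brc1cc([C@H]2Oc3c(cc(Br)c(OCOC)c3Br)C(=O)[C@@H]2O)ccc1OCOC | intermediate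
21 | tributyl(3-methylbut-2-enyl)stannane | CC(C)=CC[Sn](CCCC)(CCCC)CCCC | starting material
22 | (2R,3R)-3-hydroxy-7-(methoxymethoxy)-2-[4-(methoxymethoxy)-3-(3-methylbut-2-enyl)phenyl]-6,8-bis(3-methylbut-2-enyl)chroman-4-one | CC(C)=CCc1cc([C@H]2Oc3c(cc(CC=C(C)C)c(OCOC)c3CC=C(C)C)C(=O)[C@@H]2O)ccc1OCOC | intermediate
23 | lespeflorin B3, (2R,3R)-3,7-dihydroxy-2-[4-hydroxy-3-(3-methylbut-2-enyl)phenyl]-6,8-bis(3-methylbut-2-enyl)chroman-4-one | CC(C)=CCc1cc([C@H]2Oc3c(cc(CC=C(C)C)c(O)c3CC=C(C)C)C(=O)[C@@H]2O)ccc1O | target

Total step count: 13. Longest linear sequence: 12 steps (steps 1–4 and 6–13, from D-tyrosine); step 5 is the one-step side branch.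

Steps most likely to fail

Step 10. Hydride abstraction from the bromine-deactivated phenol may be slow. The quinone methide then has time to tautomerise toward the enol of the 1,2-dione, which erases the C3 configuration, or the closed product may be dehydrogenated further to the flavonol. The fallback sets out from 17 and comes back to the route at 19; it separates oxidation from ring closure. 17 would be oxidised with DDQ (1.0 equiv) in methanol at 0 °C, where the solvent, present in vast excess, captures the quinone methide as it forms. This should give the benzylic ether (2R)-3-(3-bromo-4-hydroxyphenyl)-1-(3,5-dibromo-2,4-dihydroxyphenyl)-2-hydroxy-3-methoxypropan-1-one F1 as a mixture of epimers at the methoxy-bearing carbon. After removal of the spent oxidant, F1 would be ionised with catalytic TsOH·H2O in dry 1,4-dioxane (rt to 40 °C). The ring-A phenol then closes the benzylic cation under thermodynamic control, the acid-mediated benzylic etherification used to close flavan-3-ols. This should give trans 19 without the product ever meeting the oxidant.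

Step 12. The threefold coupling may stall at the C8 bromide, which is flanked by two oxygens; bromides may be lost by reduction; or the prenyl group may be delivered with allylic transposition, giving 1,1-dimethylallyl isomers. The fallback sets out from 20 and comes back at 22. 20 would be coupled with allyltributylstannane (Pd(PPh3)4, toluene/DMF, 90 °C), an unhindered stannane for which transposition has no consequence. This should give (2R,3R)-6,8-diallyl-2-[3-allyl-4-(methoxymethoxy)phenyl]-3-hydroxy-7-(methoxymethoxy)chroman-4-one F2. Its three terminal alkenes would then be converted into prenyl groups by olefin cross-metathesis with 2-methyl-2-butene (second-generation Grubbs catalyst RuCl2(=CHPh)(PCy3)(H2IMes), 2-methyl-2-butene/CH2Cl2, 40 °C), giving 22.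

Step 13. Acid may induce cyclisation of the liberated ortho-prenylphenols onto their own alkenes (chroman formation), or addition of methanol to the prenyl groups, before the hindered C7 acetal is fully cleaved. The fallback sets out from 19 and comes back at the target 23; it replaces acetal by fluoride-labile silyl protection. 19 would be silylated on both phenols (TBSCl, imidazole, DMF, 0 °C → rt) to (2R,3R)-6,8-dibromo-2-[3-bromo-4-(tert-butyldimethylsilyloxy)phenyl]-7-(tert-butyldimethylsilyloxy)-3-hydroxychroman-4-one F3. F3 would undergo the same triple Stille coupling with 21 in toluene (Pd(PPh3)4, 100 °C) to (2R,3R)-7-(tert-butyldimethylsilyloxy)-2-[4-(tert-butyldimethylsilyloxy)-3-(3-methylbut-2-enyl)phenyl]-3-hydroxy-6,8-bis(3-methylbut-2-enyl)chroman-4-one F4. Buffered fluoride (TBAF/AcOH, THF, 0 °C) would then release 23 without any acid.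

Further compounds
F1 | step 10 | (2R)-3-(3-bromo-4-hydroxyphenyl)-1-(3,5-dibromo-2,4-dihydroxyphenyl)-2-hydroxy-3-methoxypropan-1-one (epimers at C3) | COC(c1ccc(O)c(Br)c1)[C@@H](O)C(=O)c1cc(Br)c(O)c(Br)c1O
F2 | step 12 | (2R,3R)-6,8-diallyl-2-[3-allyl-4-(methoxymethoxy)phenyl]-3-hydroxy-7-(methoxymethoxy)chroman-4-one | C=CCc1cc([C@H]2Oc3c(cc(CC=C)c(OCOC)c3CC=C)C(=O)[C@@H]2O)ccc1OCOC
F3 | step 13 | (2R,3R)-6,8-dibromo-2-[3-bromo-4-(tert-butyldimethylsilyloxy)phenyl]-7-(tert-butyldimethylsilyloxy)-3-hydroxychroman-4-one | Brc1cc([C@H]2Oc3c(cc(Br)c(O[Si](C)(C)C(C)(C)C)c3Br)C(=O)[C@@H]2O)ccc1O[Si](C)(C)C(C)(C)C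
F4 | step 13 | (2R,3R)-7-(tert-butyldimethylsilyloxy)-2-[4-(tert-butyldimethylsilyloxy)-3-(3-methylbut-2-enyl)phenyl]-3-hydroxy-6,8-bis(3-methylbut-2-enyl)chroman-4-one | CC(C)=CCc1cc([C@H]2Oc3c(cc(CC=C(C)C)c(O[Si](C)(C)C(C)(C)C)c3CC=C(C)C)C(=O)[C@@H]2O)ccc1O[Si](C)(C)C(C)(C)C
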